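**Retrosynthetic overview** (side chain numbered C1' at the ether CH2 to C8' at the lactone carbonyl)
1. The aryl ether is cut first: Mitsunobu union of bought 7-hydroxy-8-methoxycoumarin with an epoxy lactone primary alcohol, so the coumarin rings are not built.
2. The C2'–C3' oxirane and the γ-lactone are closed together in one Ti(OiPr)4/tartrate operation from an open-chain diol that carries the acid as a lactic acid/pivalaldehyde acetal.
3. The C6'–C7' bond comes from the Seebach lactate enolate (sets the tertiary carbinol C7') opening an (R)-terminal oxirane at CH2 (C5' already in place).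
4. The terminal oxirane comes from geranyl acetate (E-alkene inherited; ozonolysis, enamine α-chlorination, reduction, closure). Ring order: dioxolanone auxiliary, transient terminal oxirane, then trisubstituted oxirane and lactone together.

Assumption: 7-hydroxy-8-methoxycoumarin (daphnetin 8-methyl ether) is bought as a catalogue phenol; every other starting material is a bulk chemical.

**Step 1**
Reactants: 1 (S)-lactic acid; 2 pivalaldehyde
Product: 3 (2S,5S)-2-tert-butyl-5-methyl-1,3-dioxolan-4-one
Conditions: TsOH·H2O (cat.), H2SO4 (cat.), pentane, reflux, Dean–Stark; recrystallise from pentane/Et2O at −78 °C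
Reagents that add atoms: none
Why: Acid-catalysed acetalisation (first stage of Seebach's self-regeneration of stereocentres): the lactic acid centre is not touched, and the new acetal carbon equilibrates to the cis (2S) isomer, which is obtained pure by low-temperature crystallisation.

**Step 2**
Reactants: 4 geranyl acetate
Product: 6 (2E)-3-methyl-6-oxohex-2-en-1-yl acetate, via ozonide 5 (not isolated)
Conditions: O3 (1.0 equiv), CH2Cl2, −78 °C; then Me2S, −78 °C → rt
Reagents that add atoms: ozone, [O-][O+]=O
Why: Chemoselective ozonolysis with reductive work-up: the electron-rich 6,7-alkene is cleaved much faster than the 2,3-alkene, which is deactivated by the allylic acetate, so the E geometry of the remaining double bond is carried on unchanged.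

**Step 3**
Reactants: 6 (2E)-3-methyl-6-oxohex-2-en-1-yl acetate
Product: 9 (2E)-3-methyl-4-[(2R)-oxiran-2-yl]but-2-en-1-ol, via chloroaldehyde 7 (not isolated), via chlorohydrin 8 (not isolated)
Conditions: NCS (1.2 equiv), (2R,5R)-2,5-diphenylpyrrolidine (10 mol %), CH2Cl2, 0 °C → rt; then MeOH, NaBH4, 0 °C; then aq. KOH, 0 °C → rt
Reagents that add atoms: none
Why: Enamine-catalysed α-chlorination of the aldehyde (Jørgensen type) sets C5' as the S chloride through shielding of one enamine face by the C2-symmetric amine, and borohydride reduction followed by intramolecular Williamson closure inverts that carbon to the R oxirane while KOH also removes the acetate; the sense is confirmed on the first batch by the rotation of 9, and the (2S,5S) amine is used if it is found reversed.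

**Step 4**
Reactants: 3 (2S,5S)-2-tert-butyl-5-methyl-1,3-dioxolan-4-one; 9 (2E)-3-methyl-4-[(2R)-oxiran-2-yl]but-2-en-1-ol
Product: 12 (2S,5R)-2-tert-butyl-5-[(2R,4E)-2,6-dihydroxy-4-methylhex-4-en-1-yl]-5-methyl-1,3-dioxolan-4-one, via lithium enolate 10 (not isolated), via lithium alkoxide 11 (not isolated)
Conditions: 3 (1.3 equiv), LiN(iPr)2 (1.35 equiv), THF, −78 °C; 9 + n-BuLi (1.0 equiv), THF, −78 °C; combine, BF3·OEt2 (3 equiv), −78 °C, 2 h; sat. aq. NH4Cl, −78 → 0 °C; crude diol used at once
Reagents that add atoms: none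
Why: Seebach alkylation combined with BF3-assisted SN2 opening of a terminal oxirane by a lithium enolate: the enolate carbon attacks the oxirane CH2 from the face anti to tert-butyl, so the new quaternary centre keeps the sense of (S)-lactic acid (5R), the oxirane stereocentre is not touched, and the BF3-bound alkoxide does not acylate, which leaves the chain open for step 5.

**Step 5**
Reactants: 12 (2S,5R)-2-tert-butyl-5-[(2R,4E)-2,6-dihydroxy-4-methylhex-4-en-1-yl]-5-methyl-1,3-dioxolan-4-one
Product: 14 (3R,5S)-3-hydroxy-5-{[(2R,3R)-3-(hydroxymethyl)-2-methyloxiran-2-yl]methyl}-3-methyloxolan-2-one, via epoxy diol 13 (not isolated)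
Conditions: Ti(OiPr)4 (1.1 equiv), D-(−)-diisopropyl tartrate (1.3 equiv), t-BuOOH (2 equiv, decane), 4 Å molecular sieves, CH2Cl2, −25 °C, 16 h, then 0 °C, 2 h; 10% aq. tartaric acid; chromatography (removes minor diastereomers)
Reagents that add atoms: tert-butyl hydroperoxide, CC(C)(C)OO
Why: Proposed new method: Sharpless asymmetric epoxidation run as a tandem with an alkoxide ring switch; the tartrate-bound titanium peroxide coordinated to the primary allylic alcohol delivers oxygen to the alkene face that gives the (2R,3R)-oxirane (D-tartrate, same sense as geraniol, remote centres do not override it), while the titanium alkoxide of the secondary carbinol adds 5-exo-trig to the activated acetal ester carbonyl and the hemiacetal falls apart to pivalaldehyde, closing the γ-lactone without touching its two stereocentres (the ring carbon changes label from R to S only through CIP ranking); closest known reactions are the Ti(OiPr)4/tartrate epoxidation of geraniol and Ti(OiPr)4-mediated transesterification and lactonisation of hydroxy esters.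

**Step 6**
Reactants: 14 (3R,5S)-3-hydroxy-5-{[(2R,3R)-3-(hydroxymethyl)-2-methyloxiran-2-yl]methyl}-3-methyloxolan-2-one; 15 7-hydroxy-8-methoxy-2H-chromen-2-one
Product: 16 7-{[(2R,3R)-3-{[(2S,4R)-4-hydroxy-4-methyl-5-oxooxolan-2-yl]methyl}-3-methyloxiran-2-yl]methoxy}-8-methoxy-2H-chromen-2-one
Conditions: PPh3 (1.3 equiv), DIAD (1.3 equiv), THF, 0 °C → rt
Reagents that add atoms: none
Why: Mitsunobu etherification of the primary carbinol of a 2,3-epoxy alcohol with an acidic phenol (pKa about 8), an SN2 reaction at CH2 that touches no stereocentre and leaves the tertiary alcohol, the oxirane and both lactones alone.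

**Compound list**
1 | (S)-lactic acid, (2S)-2-hydroxypropanoic acid | C[C@H](O)C(=O)O | starting material
2 | pivalaldehyde, 2,2-dimethylpropanal | CC(C)(C)C=O | starting material
3 | (2S,5S)-2-tert-butyl-5-methyl-1,3-dioxolan-4-one (cis) | C[C@@H]1O[C@H](C(C)(C)C)OC1=O | intermediate
4 | geranyl acetate, (2E)-3,7-dimethylocta-2,6-dien-1-yl acetate | CC(C)=CCC/C(C)=C/COC(C)=O | starting material
5 | (2E)-5-(5,5-dimethyl-1,2,4-trioxolan-3-yl)-3-methylpent-2-en-1-yl acetate (ozonide, ring carbon unassigned) | CC1(C)OOC(CC/C(C)=C/COC(C)=O)O1 | intermediate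
6 | (2E)-3-methyl-6-oxohex-2-en-1-yl acetate | O=CCC/C(C)=C/COC(C)=O | intermediate
7 | (2E,5S)-5-chloro-3-methyl-6-oxohex-2-en-1-yl acetate | O=C[C@@H](Cl)C/C(C)=C/COC(C)=O | intermediate
8 | (2E,5S)-5-chloro-6-hydroxy-3-methylhex-2-en-1-yl acetate | OC[C@@H](Cl)C/C(C)=C/COC(C)=O | intermediate
9 | (2E)-3-methyl-4-[(2R)-oxiran-2-yl]but-2-en-1-ol | OC/C=C(C)/C[C@@H]1CO1 | intermediate
10 | lithium (2S)-2-tert-butyl-5-methyl-1,3-dioxol-4-olate | [Li+].CC1=C([O-])O[C@@H](C(C)(C)C)O1 | intermediate
11 | lithium (2E)-3-methyl-4-[(2R)-oxiran-2-yl]but-2-en-1-olate | [Li+].[O-]C/C=C(C)/C[C@@H]1CO1 | intermediate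
12 | (2S,5R)-2-tert-butyl-5-[(2R,4E)-2,6-dihydroxy-4-methylhex-4-en-1-yl]-5-methyl-1,3-dioxolan-4-one | C[C@]1(C[C@H](O)C/C(C)=C/CO)O[C@H](C(C)(C)C)OC1=O | intermediate
13 | (2S,5R)-2-tert-butyl-5-{(2R)-2-hydroxy-3-[(2R,3R)-3-(hydroxymethyl)-2-methyloxiran-2-yl]propyl}-5-methyl-1,3-dioxolan-4-one | C[C@]1(C[C@H](O)C[C@@]2(C)O[C@@H]2CO)O[C@H](C(C)(C)C)OC1=O | intermediate
14 | (3R,5S)-3-hydroxy-5-{[(2R,3R)-3-(hydroxymethyl)-2-methyloxiran-2-yl]methyl}-3-methyloxolan-2-one | OC[C@H]1O[C@]1(C)C[C@@H]2C[C@@](C)(O)C(=O)O2 | intermediate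
15 | 7-hydroxy-8-methoxy-2H-chromen-2-one | COc1c(O)ccc2ccc(=O)oc12 | starting material
16 | 7-{[(2R,3R)-3-{[(2S,4R)-4-hydroxy-4-methyl-5-oxooxolan-2-yl]methyl}-3-methyloxiran-2-yl]methoxy}-8-methoxy-2H-chromen-2-one (CNP0128940.1) | COc1c(OC[C@H]2O[C@]2(C)C[C@@H]2C[C@@](C)(O)C(=O)O2)ccc2ccc(=O)oc12 | target

**Total step count:** 6. **Longest linear sequence:** 5 steps (4 → 6 → 9 → 12 → 14 → 16); step 1 is the convergent branch.

**Three steps most likely to fail, with fallbacks**

Step 4 (enolate/oxirane coupling). The dioxolanone enolate decomposes above about −30 °C and BF3 may divert it, so conversion can be low. The fallback sets out from chlorohydrin 8, isolated by leaving out the KOH stage of step 3. Tf2O and 2,6-lutidine (CH2Cl2, −78 °C) convert its primary hydroxyl into (2E,5S)-5-chloro-3-methyl-6-[(trifluoromethanesulfonyl)oxy]hex-2-en-1-yl acetate F1. This primary triflate alkylates lithium enolate 10 at −78 °C without any Lewis acid, again anti to tert-butyl, to give (2S,5R)-2-tert-butyl-5-[(2S,4E)-6-acetoxy-2-chloro-4-methylhex-4-en-1-yl]-5-methyl-1,3-dioxolan-4-one F2. LiOH in THF/H2O (45 °C, then pH 3) removes the acetate and the pivalaldehyde acetal and lets the carboxylate displace the secondary chloride with inversion, the same net inversion at that carbon as the oxirane route. This gives (3R,5R)-3-hydroxy-5-[(2E)-4-hydroxy-2-methylbut-2-en-1-yl]-3-methyloxolan-2-one F3 (5R here and 5S in 14 are the same spatial arrangement). The Ti(OiPr)4/D-diisopropyl tartrate/t-BuOOH epoxidation of step 5 then converts F3 into 14, where the fallback rejoins the route.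

Step 5 (tandem epoxidation and ring switch). The secondary hydroxyl or the α-hydroxy lactone product may tie up the titanium tartrate and lower the selectivity, the ring switch may lag, or the free secondary alcohol may attack the new oxirane. The fallback sets out from 12. Mitsunobu etherification of its primary allylic hydroxyl with 15 (PPh3, DIAD, THF, 0 °C; the secondary alcohol reacts far more slowly) gives 7-{[(2E,5R)-6-[(2S,4R)-2-tert-butyl-4-methyl-5-oxo-1,3-dioxolan-4-yl]-5-hydroxy-3-methylhex-2-en-1-yl]oxy}-8-methoxy-2H-chromen-2-one F4. Shi epoxidation follows, with 1,2:4,5-di-O-isopropylidene-β-D-erythro-hexo-2,3-diulo-2,6-pyranose (the D-fructose-derived ketone, 30 mol %), KHSO5 (triple salt 2KHSO5·KHSO4·K2SO4), K2CO3 and Bu4NHSO4 in MeCN/dimethoxymethane/aqueous buffer at pH 10.5 and 0 °C. It needs no directing hydroxyl and sets the (2R,3R)-oxirane by reagent control through the spiro transition state, while the carbonate medium drives the ring switch to the lactone in the same flask. The fallback comes back to the route at 16.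

Step 3 (organocatalytic chlorination, reduction and closure). The enantioselectivity or its sense may be unsatisfactory, and NCS may touch the trisubstituted alkene. The fallback sets out from 6. L-Proline (20 mol %) and nitrosobenzene (CHCl3, 4 °C) effect α-aminoxylation, which puts the oxygen on C5' directly in the configuration needed, giving (2E,5R)-3-methyl-6-oxo-5-[(phenylamino)oxy]hex-2-en-1-yl acetate F5. NaBH4 in the same flask reduces it to (2E,5R)-6-hydroxy-3-methyl-5-[(phenylamino)oxy]hex-2-en-1-yl acetate F6. Zn dust in AcOH cleaves the N–O bond to (2E,5R)-5,6-dihydroxy-3-methylhex-2-en-1-yl acetate F7. Bu2SnO (2 mol %), TsCl and Et3N tosylate the primary hydroxyl selectively to (2E,5R)-5-hydroxy-3-methyl-6-[(4-methylbenzenesulfonyl)oxy]hex-2-en-1-yl acetate F8. K2CO3 in MeOH then closes the oxirane with retention at the carbinol carbon and removes the acetate, and the fallback comes back to the route at 9.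

**Further compounds**
F1 | step 4 | (2E,5S)-5-chloro-3-methyl-6-[(trifluoromethanesulfonyl)oxy]hex-2-en-1-yl acetate | CC(=O)OC/C=C(C)/C[C@H](Cl)COS(=O)(=O)C(F)(F)F
F2 | step 4 | (2S,5R)-2-tert-butyl-5-[(2S,4E)-6-acetoxy-2-chloro-4-methylhex-4-en-1-yl]-5-methyl-1,3-dioxolan-4-one | C[C@]1(C[C@@H](Cl)C/C(C)=C/COC(C)=O)O[C@H](C(C)(C)C)OC1=O
F3 | step 4 | (3R,5R)-3-hydroxy-5-[(2E)-4-hydroxy-2-methylbut-2-en-1-yl]-3-methyloxolan-2-one | OC/C=C(C)/C[C@@H]1C[C@@](C)(O)C(=O)O1
F4 | step 5 | 7-{[(2E,5R)-6-[(2S,4R)-2-tert-butyl-4-methyl-5-oxo-1,3-dioxolan-4-yl]-5-hydroxy-3-methylhex-2-en-1-yl]oxy}-8-methoxy-2H-chromen-2-one | COc1c(OC/C=C(C)/C[C@@H](O)C[C@@]2(C)O[C@H](C(C)(C)C)OC2=O)ccc2ccc(=O)oc12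
F5 | step 3 | (2E,5R)-3-methyl-6-oxo-5-[(phenylamino)oxy]hex-2-en-1-yl acetate | CC(=O)OC/C=C(C)/C[C@H](C=O)ONc1ccccc1
F6 | step 3 | (2E,5R)-6-hydroxy-3-methyl-5-[(phenylamino)oxy]hex-2-en-1-yl acetate | CC(=O)OC/C=C(C)/C[C@H](CO)ONc1ccccc1
F7 | step 3 | (2E,5R)-5,6-dihydroxy-3-methylhex-2-en-1-yl acetate | CC(=O)OC/C=C(C)/C[C@H](CO)O
F8 | step 3 | (2E,5R)-5-hydroxy-3-methyl-6-[(4-methylbenzenesulfonyl)oxy]hex-2-en-1-yl acetate | CC(=O)OC/C=C(C)/C[C@H](COS(=O)(=O)c1ccc(C)cc1)O
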